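## Retrosynthetic overview

1. The C8 acrylate ester, the C13 acetate and the C4–C5 epoxide (delivered from the free C8 hydroxyl) are added last to a (4Z)-1-oxogermacra-4,7(11)-dien-12,6-olide (21).
2. Key disconnection: the O–C6 bond of the butenolide, formed while the C1–C6 bond of the bicyclic tertiary alcohol 18 is cut. Alkoxy-radical scission unveils the ten-membered 1-ketone and the C12 ester oxygen closes onto C6.
3. Enabling feature of 18: the C1–C6 ring-fusion bond lies between C4=C5 (ring A) and the exocyclic C7=C11 enoate (on ring B), so only this scission gives a pentadienyl radical/cation. The C12 ester sits cis to C6 across C7=C11, ready for five-membered closure.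
4. 18 comes from an intramolecular Diels–Alder reaction of an acyclic silyl enol ether/trienoate. The tetrasubstituted C7=C11 alkene comes from a Z-enol triflate by Suzuki coupling. C8 is bought (glutamic-acid-derived lactone 1) and relays C10 (alkylation), C6 (key step) and C4/C5 (epoxidation).
5. Ring order: rings A and B together (step 14), then ten-membered ring and butenolide (step 15), then oxirane (step 18).

Key step: step 15

Remark 1: locants follow germacranolide numbering (C1 ketone, C4/C5 epoxide, C6 lactone carbinol, C7=C11 butenolide alkene, C8 ester carbinol, C10 methine, C12 lactone carbonyl, C13 acetoxymethyl carbon); the target is (4R,5S,6S,8S,10R) with a cis-4,5-epoxide, and O6, O8, the epoxide oxygen and the C10 methyl lie on one face.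
Remark 2: lactone 1 is taken as commercial (otherwise one tritylation of (S)-5-(hydroxymethyl)dihydrofuran-2(3H)-one).
Remark 3: compounds 17–20 are carried as mixtures at the centres erased in step 15 (C1/C6), so their SMILES leave those centres undefined; 9 and 10 are mixtures at centres erased in steps 8 and 9.

## Route

Step 1
Reactants: 1 (S)-5-(trityloxymethyl)dihydrofuran-2(3H)-one
Product: 2 (3R,5S)-3-methyl-5-(trityloxymethyl)dihydrofuran-2(3H)-one
Conditions: LiN(iPr)2, THF, −78 °C; MeI, −78 → −40 °C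
Reagents that add atoms: iodomethane, CI
Why: Alkylation of the kinetic lactone enolate (SN2 on MeI) should occur trans to the bulky trityloxymethyl group at C8, which sets C10 (3R) by 1,3-induction in the five-membered ring.

Step 2
Reactants: 2 (3R,5S)-3-methyl-5-(trityloxymethyl)dihydrofuran-2(3H)-one
Product: 3 (2R,4S)-4-hydroxy-N-methoxy-N,2-dimethyl-5-(trityloxy)pentanamide
Conditions: MeNH(OMe)·HCl, AlMe3, CH2Cl2, 0 → 20 °C; aq. Rochelle salt work-up
Reagents that add atoms: N,O-dimethylhydroxylamine hydrochloride, CNOC.Cl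
Why: Weinreb aminolysis of the lactone with the aluminium amide made in the flask should open the ring at the acyl C–O bond, free the C8 hydroxyl and store C1 as a Weinreb amide without enolising C10.

Step 3
Reactants: 3 (2R,4S)-4-hydroxy-N-methoxy-N,2-dimethyl-5-(trityloxy)pentanamide
Product: 4 (2R,4S)-4-(tert-butyldimethylsilyloxy)-N-methoxy-N,2-dimethyl-5-(trityloxy)pentanamide
Conditions: TBSCl, imidazole, DMF, 20 °C
Reagents that add atoms: tert-butyldimethylsilyl chloride, CC(C)(C)[Si](C)(C)Cl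
Why: Imidazole-mediated silylation of the secondary alcohol protects O8 and prevents relactonisation.

Step 4
Reactants: 4 (2R,4S)-4-(tert-butyldimethylsilyloxy)-N-methoxy-N,2-dimethyl-5-(trityloxy)pentanamide
Product: 5 (2R,4S)-4-(tert-butyldimethylsilyloxy)-5-hydroxy-N-methoxy-N,2-dimethylpentanamide
Conditions: H2 (1 atm), Pd(OH)2/C, EtOAc, 20 °C
Reagents that add atoms: none
Why: Hydrogenolysis of the trityl ether is clean at this stage because no alkene is present and the silyl ether and Weinreb amide are inert to H2/Pd.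

Step 5
Reactants: 5 (2R,4S)-4-(tert-butyldimethylsilyloxy)-5-hydroxy-N-methoxy-N,2-dimethylpentanamide
Product: 6 (2R,4S)-4-(tert-butyldimethylsilyloxy)-N-methoxy-N,2-dimethyl-5-oxopentanamide
Conditions: Dess–Martin periodinane, CH2Cl2, 0 → 20 °C
Reagents that add atoms: none
Why: Dess–Martin oxidation gives the α-silyloxy aldehyde under non-basic conditions that should not epimerise C8.

Step 6
Reactants: 7 tert-butyl 3-hydroxypropanoate
Product: 8 tert-butyl 3-(tert-butyldimethylsilyloxy)propanoate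
Conditions: TBSCl, imidazole, CH2Cl2, 20 °C
Reagents that add atoms: tert-butyldimethylsilyl chloride, CC(C)(C)[Si](C)(C)Cl
Why: Routine imidazole-mediated silylation of the primary alcohol provides the C11–C13 ester fragment.

Step 7
Reactants: 6 (2R,4S)-4-(tert-butyldimethylsilyloxy)-N-methoxy-N,2-dimethyl-5-oxopentanamide; 8 tert-butyl 3-(tert-butyldimethylsilyloxy)propanoate
Product: 9 tert-butyl (4S,6R)-4-(tert-butyldimethylsilyloxy)-2-[(tert-butyldimethylsilyloxy)methyl]-3-hydroxy-7-[methoxy(methyl)amino]-6-methyl-7-oxoheptanoate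
Conditions: 8, LiN(iPr)2, THF, −78 °C; then 6, −78 °C; AcOH quench
Reagents that add atoms: none
Why: Aldol addition of the ester lithium enolate should go to the far more electrophilic aldehyde and leave the Weinreb amide alone at −78 °C; the two new centres (C7, C11) are erased in steps 8 and 9, so their configuration does not matter.

Step 8
Reactants: 9 tert-butyl (4S,6R)-4-(tert-butyldimethylsilyloxy)-2-[(tert-butyldimethylsilyloxy)methyl]-3-hydroxy-7-[methoxy(methyl)amino]-6-methyl-7-oxoheptanoate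
Product: 10 tert-butyl (4S,6R)-4-(tert-butyldimethylsilyloxy)-2-[(tert-butyldimethylsilyloxy)methyl]-7-[methoxy(methyl)amino]-6-methyl-3,7-dioxoheptanoate
Conditions: Dess–Martin periodinane, CH2Cl2, 0 → 20 °C
Reagents that add atoms: none
Why: Dess–Martin oxidation of the β-hydroxy ester gives the β-keto ester, in which C11 (not C8) is the acidic position.

Step 9
Reactants: 10 tert-butyl (4S,6R)-4-(tert-butyldimethylsilyloxy)-2-[(tert-butyldimethylsilyloxy)methyl]-7-[methoxy(methyl)amino]-6-methyl-3,7-dioxoheptanoate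
Product: 11 tert-butyl (2Z,4S,6R)-4-(tert-butyldimethylsilyloxy)-2-[(tert-butyldimethylsilyloxy)methyl]-7-[methoxy(methyl)amino]-6-methyl-7-oxo-3-(trifluoromethylsulfonyloxy)hept-2-enoate
Conditions: NaH, Et2O, 0 °C; Tf2O, −78 → 0 °C
Reagents that add atoms: trifluoromethanesulfonic anhydride, O=S(=O)(OS(=O)(=O)C(F)(F)F)C(F)(F)F
Why: O-Triflation of the sodium-chelated enolate of the β-keto ester (enolate oxygen and ester carbonyl held cis by the cation) should give the Z-enol triflate with OTf cis to CO2tBu, which fixes the later C7=C11 geometry.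

Step 10
Reactants: 12 2-methylbut-1-en-3-yne
Product: 13 (E)-4,4,5,5-tetramethyl-2-(3-methylbuta-1,3-dien-1-yl)-1,3,2-dioxaborolane
Conditions: pinacolborane, ZrCp2(H)Cl (cat.), Et3N (cat.), 60 °C
Reagents that add atoms: pinacolborane, CC1(C)OBOC1(C)C
Why: Zirconium-catalysed syn hydroboration of the terminal alkyne should give the E-dienylboronate with boron at the terminal carbon.

Step 11
Reactants: 11 tert-butyl (2Z,4S,6R)-4-(tert-butyldimethylsilyloxy)-2-[(tert-butyldimethylsilyloxy)methyl]-7-[methoxy(methyl)amino]-6-methyl-7-oxo-3-(trifluoromethylsulfonyloxy)hept-2-enoate; 13 (E)-4,4,5,5-tetramethyl-2-(3-methylbuta-1,3-dien-1-yl)-1,3,2-dioxaborolane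
Product: 14 tert-butyl (2E,4E)-3-[(1S,3R)-1-(tert-butyldimethylsilyloxy)-4-[methoxy(methyl)amino]-3-methyl-4-oxobutyl]-2-[(tert-butyldimethylsilyloxy)methyl]-6-methylhepta-2,4,6-trienoate
Conditions: Pd(PPh3)4 (cat.), K3PO4, THF/H2O, 50 °C
Reagents that add atoms: none
Why: Suzuki–Miyaura coupling proceeds with retention at both partners, so C6 takes the place of OTf cis to C12 and the tetrasubstituted C7=C11 alkene is obtained with defined geometry.

Step 12
Reactants: 14 tert-butyl (2E,4E)-3-[(1S,3R)-1-(tert-butyldimethylsilyloxy)-4-[methoxy(methyl)amino]-3-methyl-4-oxobutyl]-2-[(tert-butyldimethylsilyloxy)methyl]-6-methylhepta-2,4,6-trienoate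
Product: 15 tert-butyl (2E,4E)-3-[(1S,3R)-1-(tert-butyldimethylsilyloxy)-3-methyl-4-oxopentyl]-2-[(tert-butyldimethylsilyloxy)methyl]-6-methylhepta-2,4,6-trienoate
Conditions: MeMgBr, THF, −20 → 0 °C; aq. NH4Cl
Reagents that add atoms: methylmagnesium bromide, C[Mg]Br
Why: Weinreb ketone synthesis: the chelated tetrahedral intermediate stops at the methyl ketone, and the hindered conjugated tert-butyl ester should not react.

Step 13
Reactants: 15 tert-butyl (2E,4E)-3-[(1S,3R)-1-(tert-butyldimethylsilyloxy)-3-methyl-4-oxopentyl]-2-[(tert-butyldimethylsilyloxy)methyl]-6-methylhepta-2,4,6-trienoate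
Product: 16 tert-butyl (2E,4E)-3-[(1S,3R)-1-(tert-butyldimethylsilyloxy)-3-methyl-4-(trimethylsilyloxy)pent-4-en-1-yl]-2-[(tert-butyldimethylsilyloxy)methyl]-6-methylhepta-2,4,6-trienoate
Conditions: LiN(iPr)2, Me3SiCl (in-situ quench), THF, −78 °C; non-aqueous work-up
Reagents that add atoms: chlorotrimethylsilane, C[Si](C)(C)Cl
Why: Kinetic deprotonation of the methyl group with in-situ silyl trapping should give the terminal silyl enol ether regioselectively without epimerising C10.

Step 14
Reactants: 16 tert-butyl (2E,4E)-3-[(1S,3R)-1-(tert-butyldimethylsilyloxy)-3-methyl-4-(trimethylsilyloxy)pent-4-en-1-yl]-2-[(tert-butyldimethylsilyloxy)methyl]-6-methylhepta-2,4,6-trienoate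
Product: 18 tert-butyl (E)-2-[(2S,4R)-2-(tert-butyldimethylsilyloxy)-4a-hydroxy-4,7-dimethyl-3,4,4a,5,6,8a-hexahydronaphthalen-1(2H)-ylidene]-3-(tert-butyldimethylsilyloxy)propanoate, via cycloadduct trimethylsilyl ether 17 (not isolated)
Conditions: PhMe (0.01 M), BHT, 165 °C, sealed tube; then K2CO3 (cat.), MeOH, 0 °C
Reagents that add atoms: none
Why: A thermal type 1 intramolecular Diels–Alder reaction of the 1,7,9-decatriene (electron-rich 2-silyloxy alkene onto the ester-conjugated diene) forms C2–C3 and C1–C6, hence rings A and B with C4=C5 in ring A, and methanolysis frees the tertiary C1 hydroxyl; the new centres C1 and C6 are not controlled and need not be, since both are erased in step 15.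

Step 15
Reactants: 18 tert-butyl (E)-2-[(2S,4R)-2-(tert-butyldimethylsilyloxy)-4a-hydroxy-4,7-dimethyl-3,4,4a,5,6,8a-hexahydronaphthalen-1(2H)-ylidene]-3-(tert-butyldimethylsilyloxy)propanoate
Product: 21 (4Z,6R,8S,10R)-8,13-bis(tert-butyldimethylsilyloxy)-1-oxogermacra-4,7(11)-dien-12,6-olide, via tertiary hypoiodite 19 (not isolated), via allylic iodide 20 (not isolated)
Conditions: PhI(OAc)2, I2, CH2Cl2, visible light, 20 °C; then 40 °C (dark)
Reagents that add atoms: none
Why: Proposed new method: the tertiary hypoiodite 19 formed in the flask is homolysed by visible light, the C1 alkoxy radical cleaves the C1–C6 ring-fusion bond (β-scission) because only this bond releases a pentadienyl radical (C4=C5–C6–C7=C11, conjugated to the ester), iodine-atom transfer gives the allylic iodide 20, and its ionisation lets the carbonyl oxygen of the tert-butyl ester add to C6 with loss of isobutene; the closest known reactions are the hypoiodite fragmentation of ring-fusion tertiary carbinols to ten-membered ketones (5-hydroxy steroids to 5,10-seco-ketones) and halolactonisation with tert-butyl esters as oxygen nucleophiles, whose union in one radical–polar crossover has not been shown. The ten-membered ring is unveiled by scission, not closed; the only ring closed is the butenolide, by 5-exo-trig attack of the ester oxygen on the C6 terminus of the C4–C5–C6 allyl cation, which must twist out of conjugation with C7=C11 so that its empty orbital points at the ester. The new stereocentre C6 is set under control of C8: with H8 eclipsing C7=C11 (A(1,3) strain against C13), the C9 ring chain covers one face of the sickle-shaped allyl cation and the ester oxygen, held on the other side of C7, closes on the opposite face, which gives the O6/O8-cis arrangement of the target (6R in 21). The C4=C5 bond should keep the Z geometry inherited from ring A because closure is intramolecular and fast. The step needs scission of C1–C6 rather than C1–C2 or C1–C10 (secured by the two flanking alkenes) and capture at C6 rather than C4 (five- against seven-membered ring; iodide or acetate adducts at C4 are reversible and drain into the lactone).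

Step 16
Reactants: 21 (4Z,6R,8S,10R)-8,13-bis(tert-butyldimethylsilyloxy)-1-oxogermacra-4,7(11)-dien-12,6-olide
Product: 22 (4Z,6R,8S,10R)-8,13-dihydroxy-1-oxogermacra-4,7(11)-dien-12,6-olide
Conditions: HF·pyridine, pyridine, THF, 0 → 20 °C
Reagents that add atoms: none
Why: Fluoride-mediated desilylation (Si–F bond formation) under buffered conditions should remove both silyl ethers and leave the allylic lactone, the ketone and the Z-alkene untouched.

Step 17
Reactants: 22 (4Z,6R,8S,10R)-8,13-dihydroxy-1-oxogermacra-4,7(11)-dien-12,6-olide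
Product: 23 (4Z,6R,8S,10R)-13-acetoxy-8-hydroxy-1-oxogermacra-4,7(11)-dien-12,6-olide
Conditions: AcCl, 2,4,6-collidine, CH2Cl2, −78 °C
Reagents that add atoms: acetyl chloride, CC(=O)Cl
Why: Selective acylation of the primary allylic C13 hydroxyl over the hindered secondary C8 hydroxyl is expected with acetyl chloride and collidine at low temperature.

Step 18
Reactants: 23 (4Z,6R,8S,10R)-13-acetoxy-8-hydroxy-1-oxogermacra-4,7(11)-dien-12,6-olide
Product: 24 (4R,5S,6S,8S,10R)-13-acetoxy-4,5-epoxy-8-hydroxy-1-oxogermacr-7(11)-en-12,6-olide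
Conditions: VO(acac)2 (cat.), tBuOOH (in decane), CH2Cl2, 0 → 20 °C
Reagents that add atoms: tert-butyl hydroperoxide, CC(C)(C)OO
Why: Hydroxyl-directed vanadium-catalysed epoxidation: the vanadate ester of the (bishomoallylic) C8 hydroxyl should deliver oxygen to the only electron-rich alkene, C4=C5, on the face that O8 occupies, which sets C4 and C5 together as the cis-epoxide on the O8 side (4R,5S).

Step 19
Reactants: 25 ethyl 2-(hydroxymethyl)acrylate
Product: 26 ethyl 2-[(tert-butyldimethylsilyloxy)methyl]acrylate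
Conditions: TBSCl, imidazole, CH2Cl2, 20 °C
Reagents that add atoms: tert-butyldimethylsilyl chloride, CC(C)(C)[Si](C)(C)Cl
Why: Routine silylation of the primary allylic alcohol masks the hydroxyl of the side-chain acid.

Step 20
Reactants: 26 ethyl 2-[(tert-butyldimethylsilyloxy)methyl]acrylate
Product: 27 2-[(tert-butyldimethylsilyloxy)methyl]acrylic acid
Conditions: LiOH, THF/H2O, 0 °C; then dilute HCl to pH 4
Reagents that add atoms: lithium hydroxide, [Li+].[OH-]
Why: Saponification of the ethyl ester at 0 °C should leave the silyl ether and the acrylate alkene intact.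

Step 21
Reactants: 24 (4R,5S,6S,8S,10R)-13-acetoxy-4,5-epoxy-8-hydroxy-1-oxogermacr-7(11)-en-12,6-olide; 27 2-[(tert-butyldimethylsilyloxy)methyl]acrylic acid
Product: 28 (4R,5S,6S,8S,10R)-13-acetoxy-8-{2-[(tert-butyldimethylsilyloxy)methyl]acryloyloxy}-4,5-epoxy-1-oxogermacr-7(11)-en-12,6-olide
Conditions: DCC, DMAP (cat.), CH2Cl2, 0 → 20 °C
Reagents that add atoms: none
Why: Steglich esterification acylates the secondary C8 hydroxyl at oxygen with retention and without acid that could open the epoxide.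

Step 22
Reactants: 28 (4R,5S,6S,8S,10R)-13-acetoxy-8-{2-[(tert-butyldimethylsilyloxy)methyl]acryloyloxy}-4,5-epoxy-1-oxogermacr-7(11)-en-12,6-olide
Product: 29 (4R,5S,6S,8S,10R)-13-acetoxy-4,5-epoxy-8-[2-(hydroxymethyl)acryloyloxy]-1-oxogermacr-7(11)-en-12,6-olide (CNP0258719.1)
Conditions: HF·pyridine, pyridine, THF, 0 °C
Reagents that add atoms: none
Why: Buffered fluoride desilylation of the primary allylic silyl ether should spare the epoxide, both esters and the butenolide.

## Compound list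

1 | (S)-5-(trityloxymethyl)dihydrofuran-2(3H)-one | O1[C@H](COC(c2ccccc2)(c2ccccc2)c2ccccc2)CCC1=O | starting material
2 | (3R,5S)-3-methyl-5-(trityloxymethyl)dihydrofuran-2(3H)-one | O1[C@H](COC(c2ccccc2)(c2ccccc2)c2ccccc2)C[C@@H](C)C1=O | intermediate
3 | (2R,4S)-4-hydroxy-N-methoxy-N,2-dimethyl-5-(trityloxy)pentanamide | O[C@H](COC(c1ccccc1)(c1ccccc1)c1ccccc1)C[C@@H](C)C(=O)N(C)OC | intermediate
4 | (2R,4S)-4-(tert-butyldimethylsilyloxy)-N-methoxy-N,2-dimethyl-5-(trityloxy)pentanamide | CC(C)(C)[Si](C)(C)O[C@H](COC(c1ccccc1)(c1ccccc1)c1ccccc1)C[C@@H](C)C(=O)N(C)OC | intermediate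
5 | (2R,4S)-4-(tert-butyldimethylsilyloxy)-5-hydroxy-N-methoxy-N,2-dimethylpentanamide | CC(C)(C)[Si](C)(C)O[C@H](CO)C[C@@H](C)C(=O)N(C)OC | intermediate
6 | (2R,4S)-4-(tert-butyldimethylsilyloxy)-N-methoxy-N,2-dimethyl-5-oxopentanamide | CC(C)(C)[Si](C)(C)O[C@H](C=O)C[C@@H](C)C(=O)N(C)OC | intermediate
7 | tert-butyl 3-hydroxypropanoate | OCCC(=O)OC(C)(C)C | starting material
8 | tert-butyl 3-(tert-butyldimethylsilyloxy)propanoate | CC(C)(C)[Si](C)(C)OCCC(=O)OC(C)(C)C | intermediate
9 | tert-butyl (4S,6R)-4-(tert-butyldimethylsilyloxy)-2-[(tert-butyldimethylsilyloxy)methyl]-3-hydroxy-7-[methoxy(methyl)amino]-6-methyl-7-oxoheptanoate (mixture at C2 and C3) | CC(C)(C)[Si](C)(C)O[C@H](C(O)C(CO[Si](C)(C)C(C)(C)C)C(=O)OC(C)(C)C)C[C@@H](C)C(=O)N(C)OC | intermediate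
10 | tert-butyl (4S,6R)-4-(tert-butyldimethylsilyloxy)-2-[(tert-butyldimethylsilyloxy)methyl]-7-[methoxy(methyl)amino]-6-methyl-3,7-dioxoheptanoate (C2 epimers) | CC(C)(C)[Si](C)(C)O[C@H](C(=O)C(CO[Si](C)(C)C(C)(C)C)C(=O)OC(C)(C)C)C[C@@H](C)C(=O)N(C)OC | intermediate
11 | tert-butyl (2Z,4S,6R)-4-(tert-butyldimethylsilyloxy)-2-[(tert-butyldimethylsilyloxy)methyl]-7-[methoxy(methyl)amino]-6-methyl-7-oxo-3-(trifluoromethylsulfonyloxy)hept-2-enoate | O=C(OC(C)(C)C)/C(CO[Si](C)(C)C(C)(C)C)=C(\OS(=O)(=O)C(F)(F)F)[C@@H](O[Si](C)(C)C(C)(C)C)C[C@@H](C)C(=O)N(C)OC | intermediate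
12 | 2-methylbut-1-en-3-yne | C=C(C)C#C | starting material
13 | (E)-4,4,5,5-tetramethyl-2-(3-methylbuta-1,3-dien-1-yl)-1,3,2-dioxaborolane | C=C(C)/C=C/B1OC(C)(C)C(C)(C)O1 | intermediate
14 | tert-butyl (2E,4E)-3-[(1S,3R)-1-(tert-butyldimethylsilyloxy)-4-[methoxy(methyl)amino]-3-methyl-4-oxobutyl]-2-[(tert-butyldimethylsilyloxy)methyl]-6-methylhepta-2,4,6-trienoate | O=C(OC(C)(C)C)/C(CO[Si](C)(C)C(C)(C)C)=C(\C=C\C(C)=C)[C@@H](O[Si](C)(C)C(C)(C)C)C[C@@H](C)C(=O)N(C)OC | intermediate
15 | tert-butyl (2E,4E)-3-[(1S,3R)-1-(tert-butyldimethylsilyloxy)-3-methyl-4-oxopentyl]-2-[(tert-butyldimethylsilyloxy)methyl]-6-methylhepta-2,4,6-trienoate | O=C(OC(C)(C)C)/C(CO[Si](C)(C)C(C)(C)C)=C(\C=C\C(C)=C)[C@@H](O[Si](C)(C)C(C)(C)C)C[C@@H](C)C(C)=O | intermediate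
16 | tert-butyl (2E,4E)-3-[(1S,3R)-1-(tert-butyldimethylsilyloxy)-3-methyl-4-(trimethylsilyloxy)pent-4-en-1-yl]-2-[(tert-butyldimethylsilyloxy)methyl]-6-methylhepta-2,4,6-trienoate | O=C(OC(C)(C)C)/C(CO[Si](C)(C)C(C)(C)C)=C(\C=C\C(C)=C)[C@@H](O[Si](C)(C)C(C)(C)C)C[C@@H](C)C(=C)O[Si](C)(C)C | intermediate
17 | tert-butyl (E)-2-[(2S,4R)-2-(tert-butyldimethylsilyloxy)-4,7-dimethyl-4a-(trimethylsilyloxy)-3,4,4a,5,6,8a-hexahydronaphthalen-1(2H)-ylidene]-3-(tert-butyldimethylsilyloxy)propanoate (mixture at C4a/C8a) | CC(C)(C)[Si](C)(C)O[C@H]1C[C@@H](C)C2(O[Si](C)(C)C)CCC(C)=CC2/C1=C(/CO[Si](C)(C)C(C)(C)C)C(=O)OC(C)(C)C | intermediate (not isolated)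
18 | tert-butyl (E)-2-[(2S,4R)-2-(tert-butyldimethylsilyloxy)-4a-hydroxy-4,7-dimethyl-3,4,4a,5,6,8a-hexahydronaphthalen-1(2H)-ylidene]-3-(tert-butyldimethylsilyloxy)propanoate (mixture at C4a/C8a, i.e. C1/C6) | CC(C)(C)[Si](C)(C)O[C@H]1C[C@@H](C)C2(O)CCC(C)=CC2/C1=C(/CO[Si](C)(C)C(C)(C)C)C(=O)OC(C)(C)C | intermediate
19 | tertiary hypoiodite of 18 (O–I at C4a) | CC(C)(C)[Si](C)(C)O[C@H]1C[C@@H](C)C2(OI)CCC(C)=CC2/C1=C(/CO[Si](C)(C)C(C)(C)C)C(=O)OC(C)(C)C | intermediate (not isolated)
20 | tert-butyl (4Z,8S,10R)-8,13-bis(tert-butyldimethylsilyloxy)-6-iodo-1-oxogermacra-4,7(11)-dien-12-oate (C6 epimers, C12 cis to C6) | CC(C)(C)[Si](C)(C)O[C@H]1C[C@@H](C)C(=O)CC/C(C)=C\C(I)/C1=C(/CO[Si](C)(C)C(C)(C)C)C(=O)OC(C)(C)C | intermediate (not isolated)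
21 | (4Z,6R,8S,10R)-8,13-bis(tert-butyldimethylsilyloxy)-1-oxogermacra-4,7(11)-dien-12,6-olide | CC(C)(C)[Si](C)(C)O[C@H]1C[C@@H](C)C(=O)CC/C(C)=C\[C@H]2OC(=O)C(CO[Si](C)(C)C(C)(C)C)=C12 | intermediate
22 | (4Z,6R,8S,10R)-8,13-dihydroxy-1-oxogermacra-4,7(11)-dien-12,6-olide | O[C@H]1C[C@@H](C)C(=O)CC/C(C)=C\[C@H]2OC(=O)C(CO)=C12 | intermediate
23 | (4Z,6R,8S,10R)-13-acetoxy-8-hydroxy-1-oxogermacra-4,7(11)-dien-12,6-olide | O[C@H]1C[C@@H](C)C(=O)CC/C(C)=C\[C@H]2OC(=O)C(COC(C)=O)=C12 | intermediate
24 | (4R,5S,6S,8S,10R)-13-acetoxy-4,5-epoxy-8-hydroxy-1-oxogermacr-7(11)-en-12,6-olide | O[C@H]1C[C@@H](C)C(=O)CC[C@@]2(C)O[C@H]2[C@H]2OC(=O)C(COC(C)=O)=C12 | intermediate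
25 | ethyl 2-(hydroxymethyl)acrylate | C=C(CO)C(=O)OCC | starting material
26 | ethyl 2-[(tert-butyldimethylsilyloxy)methyl]acrylate | C=C(CO[Si](C)(C)C(C)(C)C)C(=O)OCC | intermediate
27 | 2-[(tert-butyldimethylsilyloxy)methyl]acrylic acid | C=C(CO[Si](C)(C)C(C)(C)C)C(=O)O | intermediate
28 | (4R,5S,6S,8S,10R)-13-acetoxy-8-{2-[(tert-butyldimethylsilyloxy)methyl]acryloyloxy}-4,5-epoxy-1-oxogermacr-7(11)-en-12,6-olide | C=C(CO[Si](C)(C)C(C)(C)C)C(=O)O[C@H]1C[C@@H](C)C(=O)CC[C@@]2(C)O[C@H]2[C@H]2OC(=O)C(COC(C)=O)=C12 | intermediate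
29 | (4R,5S,6S,8S,10R)-13-acetoxy-4,5-epoxy-8-[2-(hydroxymethyl)acryloyloxy]-1-oxogermacr-7(11)-en-12,6-olide | C=C(CO)C(=O)O[C@H]1C[C@@H](C)C(=O)CC[C@@]2(C)O[C@H]2[C@H]2OC(=O)C(COC(C)=O)=C12 | target

## Step count and risks

Total step count: 22 (18 in the main line; 4 for the side fragments 8, 13, 26 and 27).
Longest linear sequence: 18 steps (1 → 29 through steps 1–5, 7–9, 11–18, 21, 22).

Steps most likely to fail:

1. Step 15 (proposed new method). Three things may go wrong. The electrophilic iodine reagent may add to the C4=C5 bond instead of forming the O–I bond. The allyl cation may be intercepted by acetate or iodide, or lose a proton, before the ester closes. A long-lived cation may erode the facial selectivity at C6 or the Z geometry. The fallback uses known chemistry and separates ring opening from C–O closure. It sets out from 18. A photocatalytic proton-coupled-electron-transfer ring opening ([Ir(dF(CF3)ppy)2(5,5′-d(CF3)bpy)]PF6, collidine, an aryl thiol as hydrogen-atom donor, blue light) is the known redox-neutral β-scission/hydrogen-transfer isomerisation of tertiary cycloalkanols and needs no electrophilic halogen. With hydrogen delivered to the central carbon of the pentadienyl radical it should give tert-butyl (4Z,8S,10R)-8,13-bis(tert-butyldimethylsilyloxy)-1-oxogermacra-4,7(11)-dien-12-oate F1. Wohl–Ziegler bromination (NBS, AIBN, PhCF3, 80 °C) at the doubly allylic C6 should then give the γ-bromo enoate, tert-butyl (4Z,8S,10R)-6-bromo-8,13-bis(tert-butyldimethylsilyloxy)-1-oxogermacra-4,7(11)-dien-12-oate F2. Continued heating closes the butenolide by the classical lactonisation of a cis γ-bromo enoate and returns to 21.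

2. Step 14. The cycloaddition of the 1,1-disubstituted, weakly polarised silyl enol ether may be too slow, so that loss of the enol silane, thermal loss of isobutene from the ester or oligomerisation of the triene compete. The fallback changes the dienophile to a 2-boryl alkene and sets out from 15. KN(SiMe3)2/PhNTf2 at −78 °C should give the terminal enol triflate, tert-butyl (2E,4E)-3-[(1S,3R)-1-(tert-butyldimethylsilyloxy)-3-methyl-4-(trifluoromethylsulfonyloxy)pent-4-en-1-yl]-2-[(tert-butyldimethylsilyloxy)methyl]-6-methylhepta-2,4,6-trienoate F3. Miyaura borylation (B2pin2, PdCl2(PPh3)2, KOPh, PhMe, 50 °C) should give the corresponding 4-(pinacolboryl)pent-4-enyl compound F4. A thermal intramolecular Diels–Alder reaction (PhMe, 150 °C) should give the ring-fusion tertiary boronate F5, the 4a-(pinacolboryl) analogue of 18. Oxidation (NaBO3·4H2O, THF/H2O) returns to 18.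

3. Step 18. Delivery from the remote C8 hydroxyl may be poor, so that epoxidation is slow or occurs undirected on the exposed face, or the allylic alcohol is oxidised. The fallback builds the epoxide by the halohydrin route after the ester is in place and sets out from 23. Steglich esterification with 27 should give (4Z,6R,8S,10R)-13-acetoxy-8-{2-[(tert-butyldimethylsilyloxy)methyl]acryloyloxy}-1-oxogermacra-4,7(11)-dien-12,6-olide F6. With NBS in THF/H2O the bromonium ion should form on the exposed face and water should open it at the tertiary C4 from the other face, giving the bromohydrin (4R,5R,6S,8S,10R)-13-acetoxy-5-bromo-8-{2-[(tert-butyldimethylsilyloxy)methyl]acryloyloxy}-4-hydroxy-1-oxogermacr-7(11)-en-12,6-olide F7. K2CO3 in acetone closes the epoxide with inversion at C5, placing oxygen on the face that the directed reaction was meant to reach, and returns to 28.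

Further compounds
F1 | step 15 | tert-butyl (4Z,8S,10R)-8,13-bis(tert-butyldimethylsilyloxy)-1-oxogermacra-4,7(11)-dien-12-oate (C6 methylene, C12 cis to C6) | CC(C)(C)[Si](C)(C)O[C@H]1C[C@@H](C)C(=O)CC/C(C)=C\C/C1=C(/CO[Si](C)(C)C(C)(C)C)C(=O)OC(C)(C)C
F2 | step 15 | tert-butyl (4Z,8S,10R)-6-bromo-8,13-bis(tert-butyldimethylsilyloxy)-1-oxogermacra-4,7(11)-dien-12-oate (C6 epimers) | CC(C)(C)[Si](C)(C)O[C@H]1C[C@@H](C)C(=O)CC/C(C)=C\C(Br)/C1=C(/CO[Si](C)(C)C(C)(C)C)C(=O)OC(C)(C)C
F3 | step 14 | tert-butyl (2E,4E)-3-[(1S,3R)-1-(tert-butyldimethylsilyloxy)-3-methyl-4-(trifluoromethylsulfonyloxy)pent-4-en-1-yl]-2-[(tert-butyldimethylsilyloxy)methyl]-6-methylhepta-2,4,6-trienoate | O=C(OC(C)(C)C)/C(CO[Si](C)(C)C(C)(C)C)=C(\C=C\C(C)=C)[C@@H](O[Si](C)(C)C(C)(C)C)C[C@@H](C)C(=C)OS(=O)(=O)C(F)(F)F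
F4 | step 14 | tert-butyl (2E,4E)-3-[(1S,3R)-1-(tert-butyldimethylsilyloxy)-3-methyl-4-(4,4,5,5-tetramethyl-1,3,2-dioxaborolan-2-yl)pent-4-en-1-yl]-2-[(tert-butyldimethylsilyloxy)methyl]-6-methylhepta-2,4,6-trienoate | O=C(OC(C)(C)C)/C(CO[Si](C)(C)C(C)(C)C)=C(\C=C\C(C)=C)[C@@H](O[Si](C)(C)C(C)(C)C)C[C@@H](C)C(=C)B1OC(C)(C)C(C)(C)O1
F5 | step 14 | tert-butyl (E)-2-[(2S,4R)-2-(tert-butyldimethylsilyloxy)-4,7-dimethyl-4a-(4,4,5,5-tetramethyl-1,3,2-dioxaborolan-2-yl)-3,4,4a,5,6,8a-hexahydronaphthalen-1(2H)-ylidene]-3-(tert-butyldimethylsilyloxy)propanoate (mixture at C4a/C8a) | CC(C)(C)[Si](C)(C)O[C@H]1C[C@@H](C)C2(B3OC(C)(C)C(C)(C)O3)CCC(C)=CC2/C1=C(/CO[Si](C)(C)C(C)(C)C)C(=O)OC(C)(C)C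
F6 | step 18 | (4Z,6R,8S,10R)-13-acetoxy-8-{2-[(tert-butyldimethylsilyloxy)methyl]acryloyloxy}-1-oxogermacra-4,7(11)-dien-12,6-olide | C=C(CO[Si](C)(C)C(C)(C)C)C(=O)O[C@H]1C[C@@H](C)C(=O)CC/C(C)=C\[C@H]2OC(=O)C(COC(C)=O)=C12
F7 | step 18 | (4R,5R,6S,8S,10R)-13-acetoxy-5-bromo-8-{2-[(tert-butyldimethylsilyloxy)methyl]acryloyloxy}-4-hydroxy-1-oxogermacr-7(11)-en-12,6-olide | C=C(CO[Si](C)(C)C(C)(C)C)C(=O)O[C@H]1C[C@@H](C)C(=O)CC[C@@](C)(O)[C@H](Br)[C@H]2OC(=O)C(COC(C)=O)=C12
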